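**Plan**

- Numbering (germacrane): ring carbons C1–C10; lactone O on C6, C11 on C7, ester O on C8; C12 is the lactone C=O, C13 the exocyclic CH2, C14 sits on C10 and C15 on C4.
- Retrosynthetic cuts, in order: the C8–O ester (Mitsunobu inversion of the 8-epi alcohol); C11=C13 (from a C13 bromide made by opening an O8–C13 ether); C1=C10 (ring-closing metathesis); then C11–C7 and O–C6 together; then O8–C13, C11–C12, C8–C9, C7–C8 and C4–C5 of the open chain.
- Enabling feature: O8 on C8 is vicinal to C7 and 1,5-related to C13 (O8–C8–C7–C11=C13). An O8–C13 ether can therefore hold a C13–C11–C12 malonic half acid over the C6=C7 alkene; the C11 radical closes onto C7 (temporary oxolane ring) and its carboxyl group closes onto C6 (γ-lactone ring).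
- Forward ring order: oxolane and γ-lactone in one operation on the open chain, then the ten-membered carbocycle, then the oxolane is opened and its carbon becomes the exocyclic methylene.
- Stereochemistry: C4 from an Evans alkylation; C8 (first as its epimer) from a Keck allylation; C7 and C6 from the key step, steered by C8 and by the cis-fused bicycle; C8 is inverted when the isobutyrate is put on; the 6E alkene comes from alkyne reduction and the C1=C10 geometry from the ring.

Key step: step 12

Remark: the 5-exo closure is assumed to follow the usual trans preference for a substituent on the allylic carbon, which is why C8 enters as its epimer and is inverted in step 16.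

**Route**

Step 1
Reactants: 1 (4S)-4-benzyloxazolidin-2-one; 2 hex-5-enoyl chloride
Product: 3 (4S)-4-benzyl-3-(hex-5-enoyl)oxazolidin-2-one
Conditions: Et3N, DMAP (cat.), CH2Cl2, 0 °C → rt
Reagents that add atoms: none
Why: DMAP-catalysed N-acylation attaches the chiral auxiliary to the chain that becomes C15, C4, C3, C2 and C1; no stereocentre is formed.

Step 2
Reactants: 3 (4S)-4-benzyl-3-(hex-5-enoyl)oxazolidin-2-one; 4 propargyl bromide
Product: 6 (4S)-4-benzyl-3-[(2R)-2-(prop-2-yn-1-yl)hex-5-enoyl]oxazolidin-2-one, via sodium Z-enolate 5 (not isolated)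
Conditions: NaN(SiMe3)2, THF, −78 °C; then 4, −78 → −45 °C
Reagents that add atoms: none
Why: Evans asymmetric alkylation, in which the chelated Z-enolate is attacked on the face away from the benzyl group, sets C4 as R and brings in C5–C7.

Step 3
Reactants: 6 (4S)-4-benzyl-3-[(2R)-2-(prop-2-yn-1-yl)hex-5-enoyl]oxazolidin-2-one
Product: 7 (2R)-2-(prop-2-yn-1-yl)hex-5-en-1-ol
Conditions: LiBH4, MeOH (1.1 equiv), Et2O, 0 °C
Reagents that add atoms: none
Why: reductive cleavage of the N-acyloxazolidinone should give the primary alcohol (the future C15–OH) without epimerisation and return the auxiliary.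

Step 4
Reactants: 7 (2R)-2-(prop-2-yn-1-yl)hex-5-en-1-ol
Product: 8 tert-butyl(diphenyl){[(2R)-2-(prop-2-yn-1-yl)hex-5-en-1-yl]oxy}silane
Conditions: TBDPSCl, imidazole, DMF, rt
Reagents that add atoms: tert-butyl(chloro)diphenylsilane, CC(C)(C)[Si](Cl)(c1ccccc1)c1ccccc1
Why: standard silylation of a primary alcohol with a group robust enough for the base, acetic acid and metathesis steps ahead.

Step 5
Reactants: 8 tert-butyl(diphenyl){[(2R)-2-(prop-2-yn-1-yl)hex-5-en-1-yl]oxy}silane
Product: 10 (5R)-5-{[tert-butyl(diphenyl)silyl]oxymethyl}non-8-en-2-ynal, via lithium acetylide 9 (not isolated)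
Conditions: n-BuLi, THF, −78 °C; then DMF; poured into aqueous KH2PO4
Reagents that add atoms: N,N-dimethylformamide, CN(C)C=O
Why: formylation of the lithium acetylide with buffered inverse quench gives the ynal and introduces C8.

Step 6
Reactants: 11 2-methylenepropane-1,3-diol
Product: 12 2-{[tert-butyl(diphenyl)silyl]oxymethyl}prop-2-en-1-ol
Conditions: TBDPSCl (1 equiv), imidazole, THF, 0 °C, diol in threefold excess
Reagents that add atoms: tert-butyl(chloro)diphenylsilane, CC(C)(C)[Si](Cl)(c1ccccc1)c1ccccc1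
Why: statistical monosilylation of a symmetric diol used in excess gives the C9–C10–C14 unit with C14–O protected.

Step 7
Reactants: 12 2-{[tert-butyl(diphenyl)silyl]oxymethyl}prop-2-en-1-ol
Product: 14 tributyl(2-{[tert-butyl(diphenyl)silyl]oxymethyl}prop-2-en-1-yl)stannane, via allylic mesylate 13 (not isolated)
Conditions: MsCl, Et3N, THF, −40 °C; then Bu3SnLi (from Bu3SnH and LiN(iPr)2), THF, −78 → −20 °C
Reagents that add atoms: tributylstannyllithium, [Li][Sn](CCCC)(CCCC)CCCC
Why: the stannyl anion displaces the allylic mesylate (direct and allylic displacement give the same product) to give the 2-substituted allylstannane.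

Step 8
Reactants: 10 (5R)-5-{[tert-butyl(diphenyl)silyl]oxymethyl}non-8-en-2-ynal; 14 tributyl(2-{[tert-butyl(diphenyl)silyl]oxymethyl}prop-2-en-1-yl)stannane
Product: 15 (4S,8R)-2,8-bis{[tert-butyl(diphenyl)silyl]oxymethyl}dodeca-1,11-dien-5-yn-4-ol
Conditions: (S)-BINOL (0.2 equiv), Ti(OiPr)4 (0.1 equiv), 4 Å molecular sieves, CH2Cl2, −20 °C
Reagents that add atoms: none
Why: Keck asymmetric allylation forms C8–C9 and the chiral BINOL–titanium Lewis acid should set the carbinol C8 as S (the C8 epimer of the target, as the tether needs); the other BINOL enantiomer is used if the facial sense proves opposite.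

Step 9
Reactants: 15 (4S,8R)-2,8-bis{[tert-butyl(diphenyl)silyl]oxymethyl}dodeca-1,11-dien-5-yn-4-ol
Product: 16 (4S,5E,8R)-2,8-bis{[tert-butyl(diphenyl)silyl]oxymethyl}dodeca-1,5,11-trien-4-ol
Conditions: NaAlH2(OCH2CH2OMe)2, THF, 0 °C → rt; aqueous Rochelle salt
Reagents that add atoms: none
Why: hydroxyl-directed trans-hydroalumination of the propargylic alcohol and protonolysis should give only the E C6=C7 alkene.

Step 10
Reactants: 16 (4S,5E,8R)-2,8-bis{[tert-butyl(diphenyl)silyl]oxymethyl}dodeca-1,5,11-trien-4-ol; 17 tert-butyl acrylate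
Product: 18 tert-butyl 3-{[(4S,5E,8R)-2,8-bis{[tert-butyl(diphenyl)silyl]oxymethyl}dodeca-1,5,11-trien-4-yl]oxy}propanoate
Conditions: KOtBu (0.1 equiv), 17 (3 equiv), THF, 0 °C
Reagents that add atoms: none
Why: base-catalysed oxa-Michael addition of the secondary alkoxide to the acrylate makes the O8–C13 ether and brings in C13 and C11; the tert-butyl ester prevents transesterification.

Step 11
Reactants: 18 tert-butyl 3-{[(4S,5E,8R)-2,8-bis{[tert-butyl(diphenyl)silyl]oxymethyl}dodeca-1,5,11-trien-4-yl]oxy}propanoate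
Product: 20 malonic half acid 3-tert-butoxy-3-oxo-2-({[(4S,5E,8R)-2,8-bis{[tert-butyl(diphenyl)silyl]oxymethyl}dodeca-1,5,11-trien-4-yl]oxy}methyl)propanoic acid (both C11 epimers), via lithium ester enolate 19 (not isolated)
Conditions: LiN(iPr)2 (1.15 equiv), THF, −78 °C; then CO2 (gas), −78 °C; cold 1 M HCl
Reagents that add atoms: carbon dioxide, O=C=O
Why: the kinetic ester enolate, whose loss of the β-alkoxide is slow at −78 °C, is carboxylated to the malonic half acid; the new carbon becomes C12.

Step 12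
Reactants: 20 malonic half acid
Product: 21 cis-fused 3,7-dioxabicyclo[3.3.0]octan-2-one (γ-lactone C12–O–C6–C7–C11 fused along C7–C11 to the oxolane C11–C13–O8–C8–C7) with the tert-butyl ester on C11, the C5–C1 chain on C6 and the C9–C10–C14 chain on C8; configuration 4R,6R,7R,8S,11R
Conditions: Mn(OAc)3·2H2O (2.5 equiv), KOAc, AcOH (0.02 M), 25 → 45 °C, argon
Reagents that add atoms: none
Why: Mn(OAc)3 (trivalent manganese) forms the manganese enolate of the half acid and electron transfer gives the C11 malonyl radical, which adds to C7 of the E alkene; a second equivalent oxidises the resulting C6 radical within its carboxylate complex so that the carboxyl oxygen bonds to C6. The closest known reaction type is the manganese triacetate oxidative free-radical cyclisation with lactone termination, as used for alkenyl malonic half acids and cyanoacetic acids. The oxolane closes 5-exo-trig (C11 onto C7) and the lactone closes 5-exo by carboxylate capture of the oxidised C6 centre. C7 is set by the chair-like 5-exo transition state with the C9 chain on C8 pseudo-equatorial, so the new C7–C6 bond ends up trans to that chain; C11 is set by the requirement for a cis-fused bicycle; C6 is set because the C5 chain takes the convex exo face during lactone closure, which gives the trans H6/H7 relation of the target. The step needs 5-exo rather than 6-endo addition, carboxylate capture of the C6 radical rather than hydrogen abstraction or β-hydride loss, and no reaction at the two terminal alkenes; the three-atom ether tether, the free carboxyl group held next to C6, the omission of a copper co-oxidant and the larger ring sizes needed to reach the other alkenes should secure these.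

Step 13
Reactants: 21 bicyclic lactone tert-butyl ester
Product: 23 the same cis-fused 3,7-dioxabicyclo[3.3.0]octan-2-one with H on C11 (4R,6R,7R,8S,11S), via C11 carboxylic acid 22 (not isolated)
Conditions: Me3SiOTf, 2,6-lutidine, CH2Cl2, 0 °C; aqueous work-up; then toluene, 100 °C
Reagents that add atoms: none
Why: the silyl triflate cleaves the tert-butyl ester without protic acid, and the malonic-type acid loses CO2 on warming; the enol can only be protonated to the cis-fused bicycle.

Step 14
Reactants: 23 bicyclic lactone with two alkenyl chains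
Product: 24 tricycle in which the ten-membered carbocycle is closed (C1=C10 with C2 and C9 cis, E by CIP; γ-lactone on C6/C7, oxolane on C7/C8; 4R,6R,7R,8S,11S)
Conditions: second-generation Grubbs catalyst (10 mol%), toluene (1 mM), 80 °C
Reagents that add atoms: none
Why: ring-closing metathesis of the monosubstituted and the 1,1-disubstituted alkene, whose chains sit on the same convex face of the rigid bicycle, should close the ten-membered ring, which can only hold the olefin with C2 and C9 cis.

Step 15
Reactants: 24 tricycle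
Product: 26 bromo alcohol: ten-membered ring with trans-fused γ-lactone carrying CH2Br on C11 and a free 8α-hydroxyl (4R,6R,7R,8S,11R), via dimethylborinate 25 (not isolated)
Conditions: Me2BBr, CH2Cl2, −78 → 0 °C; aqueous NaHCO3
Reagents that add atoms: bromodimethylborane, CB(C)Br
Why: the boron Lewis acid binds the oxolane oxygen and bromide attacks the less hindered primary C13 (ether cleavage by a dialkylboron bromide), which frees O8 without forming an alkoxide next to the lactone and makes C13 a leaving-group carbon.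

Step 16
Reactants: 26 bromo alcohol; 27 isobutyric acid
Product: 28 bromo ester: as 26 but with an 8β-isobutyryloxy group (4R,6R,7S,8R,11R)
Conditions: PPh3, DIAD, toluene, 0 °C → rt
Reagents that add atoms: none
Why: Mitsunobu reaction, in which isobutyrate displaces the oxyphosphonium at C8 with inversion, gives the 8R ester of the target.

Step 17
Reactants: 28 bromo ester
Product: 29 14,15-bis-O-(tert-butyldiphenylsilyl) ether of the target
Conditions: DBU, CH2Cl2, 0 °C → rt
Reagents that add atoms: none
Why: E1cB loss of HBr from the β-bromo lactone is the standard way to unmask an α-methylene lactone; C11 loses its stereocentre and C13 becomes the exocyclic CH2.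

Step 18
Reactants: 29 bis-silyl ether of the target
Product: 30 target CNP0361020.1
Conditions: HF·pyridine, pyridine, THF, 0 °C → rt
Reagents that add atoms: none
Why: buffered fluoride should cleave both primary silyl ethers and leave the α-methylene lactone and the isobutyrate untouched.

**Compound list**

1 | (4S)-4-benzyloxazolidin-2-one | O=C1N[C@@H](Cc2ccccc2)CO1 | starting material
2 | hex-5-enoyl chloride | C=CCCCC(Cl)=O | starting material
3 | (4S)-4-benzyl-3-(hex-5-enoyl)oxazolidin-2-one | C=CCCCC(=O)N1[C@@H](Cc2ccccc2)COC1=O | intermediate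
4 | propargyl bromide | C#CCBr | starting material
5 | sodium Z-enolate of 3 (not isolated) | C=CCC/C=C(\[O-])N1[C@@H](Cc2ccccc2)COC1=O.[Na+] | intermediate
6 | (4S)-4-benzyl-3-[(2R)-2-(prop-2-yn-1-yl)hex-5-enoyl]oxazolidin-2-one | C=CCC[C@H](CC#C)C(=O)N1[C@@H](Cc2ccccc2)COC1=O | intermediate
7 | (2R)-2-(prop-2-yn-1-yl)hex-5-en-1-ol | C=CCC[C@@H](CO)CC#C | intermediate
8 | tert-butyl(diphenyl){[(2R)-2-(prop-2-yn-1-yl)hex-5-en-1-yl]oxy}silane | C=CCC[C@@H](CO[Si](c1ccccc1)(c1ccccc1)C(C)(C)C)CC#C | intermediate
9 | lithium acetylide of 8 (not isolated) | C=CCC[C@@H](CO[Si](c1ccccc1)(c1ccccc1)C(C)(C)C)CC#[C-].[Li+] | intermediate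
10 | (5R)-5-{[tert-butyl(diphenyl)silyl]oxymethyl}non-8-en-2-ynal | C=CCC[C@@H](CO[Si](c1ccccc1)(c1ccccc1)C(C)(C)C)CC#CC=O | intermediate
11 | 2-methylenepropane-1,3-diol | C=C(CO)CO | starting material
12 | 2-{[tert-butyl(diphenyl)silyl]oxymethyl}prop-2-en-1-ol | C=C(CO)CO[Si](c1ccccc1)(c1ccccc1)C(C)(C)C | intermediate
13 | methanesulfonate of 12 (not isolated) | C=C(COS(C)(=O)=O)CO[Si](c1ccccc1)(c1ccccc1)C(C)(C)C | intermediate
14 | tributyl(2-{[tert-butyl(diphenyl)silyl]oxymethyl}prop-2-en-1-yl)stannane | C=C(C[Sn](CCCC)(CCCC)CCCC)CO[Si](c1ccccc1)(c1ccccc1)C(C)(C)C | intermediate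
15 | (4S,8R)-2,8-bis{[tert-butyl(diphenyl)silyl]oxymethyl}dodeca-1,11-dien-5-yn-4-ol | C=CCC[C@@H](CO[Si](c1ccccc1)(c1ccccc1)C(C)(C)C)CC#C[C@@H](O)CC(=C)CO[Si](c1ccccc1)(c1ccccc1)C(C)(C)C | intermediate
16 | (4S,5E,8R)-2,8-bis{[tert-butyl(diphenyl)silyl]oxymethyl}dodeca-1,5,11-trien-4-ol | C=CCC[C@@H](CO[Si](c1ccccc1)(c1ccccc1)C(C)(C)C)C/C=C/[C@@H](O)CC(=C)CO[Si](c1ccccc1)(c1ccccc1)C(C)(C)C | intermediate
17 | tert-butyl acrylate | C=CC(=O)OC(C)(C)C | starting material
18 | tert-butyl 3-{[(4S,5E,8R)-2,8-bis{[tert-butyl(diphenyl)silyl]oxymethyl}dodeca-1,5,11-trien-4-yl]oxy}propanoate | C=CCC[C@@H](CO[Si](c1ccccc1)(c1ccccc1)C(C)(C)C)C/C=C/[C@H](CC(=C)CO[Si](c1ccccc1)(c1ccccc1)C(C)(C)C)OCCC(=O)OC(C)(C)C | intermediate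
19 | lithium enolate of 18 (not isolated) | C=CCC[C@@H](CO[Si](c1ccccc1)(c1ccccc1)C(C)(C)C)C/C=C/[C@H](CC(=C)CO[Si](c1ccccc1)(c1ccccc1)C(C)(C)C)OCC=C([O-])OC(C)(C)C.[Li+] | intermediate
20 | malonic half acid: 3-tert-butoxy-3-oxo-2-({[(4S,5E,8R)-2,8-bis{[tert-butyl(diphenyl)silyl]oxymethyl}dodeca-1,5,11-trien-4-yl]oxy}methyl)propanoic acid, C11 epimers | C=CCC[C@@H](CO[Si](c1ccccc1)(c1ccccc1)C(C)(C)C)C/C=C/[C@H](CC(=C)CO[Si](c1ccccc1)(c1ccccc1)C(C)(C)C)OCC(C(=O)O)C(=O)OC(C)(C)C | intermediate
21 | cis-fused 3,7-dioxabicyclo[3.3.0]octan-2-one, tert-butyl ester on C11, chains on C6 and C8 (4R,6R,7R,8S,11R) | O=C1O[C@H](C[C@H](CO[Si](c3ccccc3)(c3ccccc3)C(C)(C)C)CCC=C)[C@H]2[C@H](CC(=C)CO[Si](c3ccccc3)(c3ccccc3)C(C)(C)C)OC[C@@]12C(=O)OC(C)(C)C | intermediate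
22 | C11 carboxylic acid of 21 (not isolated) | O=C1O[C@H](C[C@H](CO[Si](c3ccccc3)(c3ccccc3)C(C)(C)C)CCC=C)[C@H]2[C@H](CC(=C)CO[Si](c3ccccc3)(c3ccccc3)C(C)(C)C)OC[C@@]12C(=O)O | intermediate
23 | cis-fused 3,7-dioxabicyclo[3.3.0]octan-2-one with H on C11 (4R,6R,7R,8S,11S) | O=C1O[C@H](C[C@H](CO[Si](c3ccccc3)(c3ccccc3)C(C)(C)C)CCC=C)[C@H]2[C@H](CC(=C)CO[Si](c3ccccc3)(c3ccccc3)C(C)(C)C)OC[C@@H]12 | intermediate
24 | tricycle: ten-membered carbocycle with γ-lactone on C6/C7 and oxolane on C7/C8 (4R,6R,7R,8S,11S; C1=C10 E by CIP) | O=C1O[C@@H]2C[C@H](CO[Si](c4ccccc4)(c4ccccc4)C(C)(C)C)CC/C=C(/CO[Si](c4ccccc4)(c4ccccc4)C(C)(C)C)C[C@@H]3OC[C@@H]1[C@@H]23 | intermediate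
25 | O8 dimethylborinate of 26 (not isolated) | BrC[C@H]1C(=O)O[C@@H]2C[C@H](CO[Si](c3ccccc3)(c3ccccc3)C(C)(C)C)CC/C=C(/CO[Si](c3ccccc3)(c3ccccc3)C(C)(C)C)C[C@H](OB(C)C)[C@@H]12 | intermediate
26 | bromo alcohol: 11-bromomethyl γ-lactone with free 8α-OH (4R,6R,7R,8S,11R) | BrC[C@H]1C(=O)O[C@@H]2C[C@H](CO[Si](c3ccccc3)(c3ccccc3)C(C)(C)C)CC/C=C(/CO[Si](c3ccccc3)(c3ccccc3)C(C)(C)C)C[C@H](O)[C@@H]12 | intermediate
27 | isobutyric acid | CC(C)C(=O)O | starting material
28 | bromo ester: 11-bromomethyl γ-lactone with 8β-isobutyryloxy group (4R,6R,7S,8R,11R) | BrC[C@H]1C(=O)O[C@@H]2C[C@H](CO[Si](c3ccccc3)(c3ccccc3)C(C)(C)C)CC/C=C(/CO[Si](c3ccccc3)(c3ccccc3)C(C)(C)C)C[C@@H](OC(=O)C(C)C)[C@@H]12 | intermediate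
29 | 14,15-bis-O-(tert-butyldiphenylsilyl) ether of the target (4R,6R,7S,8R) | C=C1C(=O)O[C@@H]2C[C@H](CO[Si](c3ccccc3)(c3ccccc3)C(C)(C)C)CC/C=C(/CO[Si](c3ccccc3)(c3ccccc3)C(C)(C)C)C[C@@H](OC(=O)C(C)C)[C@@H]12 | intermediate
30 | CNP0361020.1 (4R,6R,7S,8R) | C=C1C(=O)O[C@@H]2C[C@H](CO)CC/C=C(/CO)C[C@@H](OC(=O)C(C)C)[C@@H]12 | target

**Totals and risks**

Total step count: 18. Longest linear sequence: 16 steps (steps 1–5 and 8–18); steps 6 and 7 make the allylstannane branch.

Step 12. The C6 radical may abstract hydrogen or lose a β-hydrogen instead of being captured by the carboxyl group, the 5-exo closure may show poor facial selectivity at C7, or the half acid may decarboxylate oxidatively. The fallback separates radical C–C formation from ionic C–O formation; it sets out from 16 and returns at 23. Alcohol 16 is added to tert-butyl 2-bromoacrylate (KOtBu cat., THF) to give the α-bromo ester F1. A bromine atom-transfer 5-exo cyclisation (CuBr, tris(2-pyridylmethyl)amine, benzene, 60 °C) gives the oxolane bromide F2 with the C11–C7 bond in place. AgOTf with 2,6-lutidine then ionises the C6 bromide, the tert-butyl ester carbonyl closes the lactone with the C5 chain on the convex face, and isobutene is lost to give 23.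

Step 14. Intermolecular metathesis may outrun closure of the strained ten-membered ring, and the 1,1-disubstituted alkene may engage too slowly. The fallback moves ring closure to an open-chain lactone; it sets out from 23 and returns at 28. The oxolane of 23 is opened with Me2BBr to the open-chain bromo alcohol F3, and a Mitsunobu reaction with 27 gives the open-chain bromo ester F4 with the natural C8 configuration. F4, in which rotation about C7–C8 is free, is closed with the second-generation Grubbs catalyst under high dilution to give 28.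

Step 16. Displacement at the hindered ring carbinol may be slow, so that elimination across C8–C9 or acyl transfer with retention takes over. The fallback replaces substitution by oxidation and reduction; it sets out from 26 and returns at 28. Dess–Martin periodinane (CH2Cl2, NaHCO3) gives the C8 ketone F5. NaBH4 with CeCl3·7H2O in MeOH at −78 °C should deliver hydride to the α face, away from C11 and its bromomethyl group, to give the 8β alcohol F6. Isobutyric anhydride with DMAP and pyridine acylates F6 to 28; any loss of HBr at this stage only anticipates step 17.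

Further compounds
F1 | step 12 | tert-butyl 2-bromo-3-{[(4S,5E,8R)-2,8-bis{[tert-butyl(diphenyl)silyl]oxymethyl}dodeca-1,5,11-trien-4-yl]oxy}propanoate | C=CCC[C@@H](CO[Si](c1ccccc1)(c1ccccc1)C(C)(C)C)C/C=C/[C@H](CC(=C)CO[Si](c1ccccc1)(c1ccccc1)C(C)(C)C)OCC(Br)C(=O)OC(C)(C)C
F2 | step 12 | oxolane bromide: tert-butyl oxolane-3-carboxylate (C11) with the 1-bromoalkyl chain (Br on C6) on C7 and the C9–C10–C14 chain on C8, C6 and C11 epimers | C=CCC[C@@H](CO[Si](c2ccccc2)(c2ccccc2)C(C)(C)C)CC(Br)[C@H]1[C@H](CC(=C)CO[Si](c2ccccc2)(c2ccccc2)C(C)(C)C)OCC1C(=O)OC(C)(C)C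
F3 | step 14 | open-chain bromo alcohol: 11-bromomethyl γ-lactone with the C5–C1 chain on C6 and the 8S carbinol chain on C7 | BrC[C@H]1C(=O)O[C@H](C[C@H](CO[Si](c2ccccc2)(c2ccccc2)C(C)(C)C)CCC=C)[C@H]1[C@@H](O)CC(=C)CO[Si](c2ccccc2)(c2ccccc2)C(C)(C)C
F4 | step 14 | open-chain bromo ester: as F3 but with the 8R isobutyrate | BrC[C@H]1C(=O)O[C@H](C[C@H](CO[Si](c2ccccc2)(c2ccccc2)C(C)(C)C)CCC=C)[C@H]1[C@H](OC(=O)C(C)C)CC(=C)CO[Si](c2ccccc2)(c2ccccc2)C(C)(C)C
F5 | step 16 | C8 ketone of 26 | BrC[C@H]1C(=O)O[C@@H]2C[C@H](CO[Si](c3ccccc3)(c3ccccc3)C(C)(C)C)CC/C=C(/CO[Si](c3ccccc3)(c3ccccc3)C(C)(C)C)CC(=O)[C@@H]12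
F6 | step 16 | 8β alcohol (C8 epimer of 26) | BrC[C@H]1C(=O)O[C@@H]2C[C@H](CO[Si](c3ccccc3)(c3ccccc3)C(C)(C)C)CC/C=C(/CO[Si](c3ccccc3)(c3ccccc3)C(C)(C)C)C[C@@H](O)[C@@H]12
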